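**Plan**
1. The first cut is the bond between the carbinol carbon and the vinylic CH of the (E)-trisubstituted alkene. It gives aldehyde 8 (ring A, the dimethyl-methylidene-cyclohexene) and alkenyl iodide 17 (ring B, the bromohydrin ring).
2. Ring A is then cut at the CMe2–CH(CH2O) ring bond and traced back to geranyl acetate. Ring B is cut at its C–CH3, C–Br and side-chain =C–CH3/C–I bonds and traced back to a cyclohexene-oxide ester.
3. Forward: ring A is closed from the acyclic C10 chain (steps 1–6). Ring B is bought as a six-membered ring and decorated (steps 7–13). The two C10 halves are joined in the last step without protecting groups.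
4. Enabling feature: the carbinol carbon is a secondary allylic alcohol. One neighbour is an sp2 CH. The other is the ring-A stereocentre, which sits between the quaternary CMe2 carbon and the C(=CH2) carbon. An alkenyl-metal/aldehyde addition therefore forms the bond, and the size difference between these two flanking ring carbons sets the new centre.
5. Stereochemistry of ring A: the Shi epoxide centre is relayed to the ring CH by a chair radical cyclisation and is then erased. The E alkene comes from syn-carboalumination.
6. Stereochemistry of ring B: the side-chain carbon comes from the epoxy ester, C–Br from two successive inversions, and the tertiary carbinol from equatorial methyl delivery.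

Key step: step 14

Assumption: epoxy ester 9 and the L-fructose-derived enantiomer of the Shi ketone are taken as purchasable. Compound 9 is otherwise two routine steps (bromolactonisation, ethanolysis) from (S)-cyclohex-3-ene-1-carboxylic acid.

Step 1
Reactants: 1 geranyl acetate
Product: 2 (2E)-5-[(2S)-3,3-dimethyloxiran-2-yl]-3-methylpent-2-en-1-yl acetate
Conditions: L-fructose-derived Shi ketone (30 mol %), Oxone (2KHSO5·KHSO4·K2SO4, 1 equiv of KHSO5), K2CO3, Bu4NHSO4, MeCN–CH2(OMe)2–aq. buffer, 0 °C
Reagents that add atoms: potassium peroxymonosulfate, [K+].[O-]S(=O)(=O)OO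
Why: Shi epoxidation by the chiral dioxirane should attack only the electron-rich 6,7-alkene, because the 2,3-alkene is deactivated by the allylic acetate, and the L-series ketone should deliver the (S)-epoxide through the spiro transition state.

Step 2
Reactants: 2 (2E)-5-[(2S)-3,3-dimethyloxiran-2-yl]-3-methylpent-2-en-1-yl acetate
Product: 3 [(1R,3S)-3-hydroxy-2,2-dimethyl-6-methylidenecyclohexyl]methyl acetate
Conditions: Cp2TiCl2 (2.5 equiv), Mn dust, THF (degassed), rt; then aq. NaH2PO4
Reagents that add atoms: none
Why: In this titanocene-mediated radical epoxypolyene cyclisation, Cp2TiCl opens the epoxide to the tertiary radical, which closes 6-endo on the trisubstituted alkene through a chair with the titanoxy and acetoxymethyl groups both equatorial (cis-1,3, which sets the ring CH as R), and the new tertiary radical is trapped by a second Cp2TiCl and loses Cp2Ti(H)Cl toward the methyl group to give the exocyclic methylidene.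

Step 3
Reactants: 3 [(1R,3S)-3-hydroxy-2,2-dimethyl-6-methylidenecyclohexyl]methyl acetate
Product: 4 [(1R)-2,2-dimethyl-6-methylidene-3-oxocyclohexyl]methyl acetate
Conditions: Dess–Martin periodinane, pyridine, CH2Cl2, 0 °C to rt
Reagents that add atoms: none
Why: Dess–Martin oxidation of the secondary alcohol is neutral, so the acetate, the exocyclic alkene and the remote ring stereocentre should stay untouched.

Step 4
Reactants: 4 [(1R)-2,2-dimethyl-6-methylidene-3-oxocyclohexyl]methyl acetate
Product: 5 [(1R,3E)-2,2-dimethyl-6-methylidene-3-[2-(4-methylbenzenesulfonyl)hydrazinylidene]cyclohexyl]methyl acetate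
Conditions: TsNHNH2, EtOH, 60 °C
Reagents that add atoms: 4-methylbenzenesulfonohydrazide, Cc1ccc(cc1)S(=O)(=O)NN
Why: Hydrazone condensation works on ketones flanked by a gem-dimethyl carbon, and the NHTs group should settle on the side of the ring CH2, away from the quaternary carbon.

Step 5
Reactants: 5 [(1R,3E)-2,2-dimethyl-6-methylidene-3-[2-(4-methylbenzenesulfonyl)hydrazinylidene]cyclohexyl]methyl acetate
Product: 7 [(1R)-2,2-dimethyl-6-methylidenecyclohex-3-en-1-yl]methanol, via alkenyllithium alkoxide 6 (not isolated)
Conditions: MeLi (6 equiv), Et2O, −78 °C to rt; then H2O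
Reagents that add atoms: none
Why: In this Shapiro reaction the only α-hydrogens lie on the ring CH2, so the dianion loses sulfinate and N2 to give a single alkenyllithium that is protonated on work-up, while the excess MeLi removes the acetate in the same flask.

Step 6
Reactants: 7 [(1R)-2,2-dimethyl-6-methylidenecyclohex-3-en-1-yl]methanol
Product: 8 (1R)-2,2-dimethyl-6-methylidenecyclohex-3-ene-1-carbaldehyde
Conditions: Dess–Martin periodinane, pyridine, CH2Cl2, 0 °C; used at once
Reagents that add atoms: none
Why: Buffered Dess–Martin oxidation reaches the aldehyde without free acid or strong base, so the labile α-centre should keep its configuration and the exocyclic alkene should stay out of conjugation.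

Step 7
Reactants: 9 ethyl (1S,3S,6R)-7-oxabicyclo[4.1.0]heptane-3-carboxylate
Product: 10 ethyl (1S,3R,4R)-4-hydroxy-3-[(4-methylbenzenesulfonyl)oxy]cyclohexane-1-carboxylate
Conditions: anhydrous p-TsOH (1.05 equiv), CH2Cl2, 0 °C
Reagents that add atoms: 4-methylbenzenesulfonic acid, Cc1ccc(cc1)S(=O)(=O)O
Why: Epoxide opening by a sulfonic acid should follow the Fürst–Plattner rule in the half-chair that keeps the ester equatorial, so the sulfonate enters with inversion at the carbon 1,3 to the ester, the same regiochemistry that amine nucleophiles show on this epoxide.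

Step 8
Reactants: 10 ethyl (1S,3R,4R)-4-hydroxy-3-[(4-methylbenzenesulfonyl)oxy]cyclohexane-1-carboxylate
Product: 11 ethyl (1S,3R)-3-[(4-methylbenzenesulfonyl)oxy]-4-oxocyclohexane-1-carboxylate
Conditions: Dess–Martin periodinane, pyridine, CH2Cl2, 0 °C to rt
Reagents that add atoms: none
Why: Dess–Martin oxidation converts the secondary alcohol into the ketone under conditions too mild to enolise the sulfonate-bearing centre.

Step 9
Reactants: 11 ethyl (1S,3R)-3-[(4-methylbenzenesulfonyl)oxy]-4-oxocyclohexane-1-carboxylate
Product: 12 ethyl (1S,3S)-3-bromo-4-oxocyclohexane-1-carboxylate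
Conditions: Bu4NBr (0.98 equiv), acetone, −10 to 0 °C; used crude
Reagents that add atoms: tetrabutylammonium bromide, CCCC[N+](CCCC)(CCCC)CCCC.[Br-]
Why: In this SN2 displacement of an α-sulfonyloxy ketone the axial C–O bond overlaps with the carbonyl π system, bromide enters from the equatorial side with inversion to place bromine cis to the ester, and keeping bromide as the limiting reagent leaves no free halide to exchange with the product.

Step 10
Reactants: 12 ethyl (1S,3S)-3-bromo-4-oxocyclohexane-1-carboxylate
Product: 13 ethyl (1S,3S,4R)-3-bromo-4-hydroxy-4-methylcyclohexane-1-carboxylate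
Conditions: MeTi(OiPr)3 (1.5 equiv, distilled), Et2O–hexane, −20 °C to rt; then aq. NH4F
Reagents that add atoms: methyltitanium triisopropoxide MeTi(OiPr)3, C[Ti](OC(C)C)(OC(C)C)OC(C)C
Why: This carbonyl addition of a non-basic methyltitanium reagent is the classical α-haloketone entry to cis-halohydrins; it spares the ester and the enolisable C–Br centre, and attack from the equatorial side is favoured by the bulk of the reagent and by the equatorial bromine (which the oxygen would eclipse in axial attack), so methyl ends equatorial and OH axial, cis to bromine.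

Step 11
Reactants: 13 ethyl (1S,3S,4R)-3-bromo-4-hydroxy-4-methylcyclohexane-1-carboxylate
Product: 14 (1S,3S,4R)-3-bromo-4-hydroxy-4-methylcyclohexane-1-carbaldehyde
Conditions: DIBAL-H (iBu2AlH, 2.1 equiv), CH2Cl2, −78 °C; then Rochelle salt
Reagents that add atoms: none
Why: Partial ester reduction stops at the aluminium hemiacetal at −78 °C after the first equivalent has been consumed by the hydroxyl group, and the secondary bromide is inert to DIBAL-H at this temperature.

Step 12
Reactants: 14 (1S,3S,4R)-3-bromo-4-hydroxy-4-methylcyclohexane-1-carbaldehyde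
Product: 15 (1R,2S,4S)-2-bromo-4-ethynyl-1-methylcyclohexan-1-ol
Conditions: dimethyl (1-diazo-2-oxopropyl)phosphonate, K2CO3, MeOH, 0 °C to rt
Reagents that add atoms: dimethyl (1-diazo-2-oxopropyl)phosphonate, COP(=O)(OC)C(=[N+]=[N-])C(C)=O
Why: Ohira–Bestmann homologation needs only carbonate base, the equatorial formyl group is already the more stable epimer, and a cis-bromohydrin cannot close to an epoxide because O and Br cannot become antiperiplanar.

Step 13
Reactants: 15 (1R,2S,4S)-2-bromo-4-ethynyl-1-methylcyclohexan-1-ol
Product: 17 (1R,2S,4S)-2-bromo-4-[(1E)-1-iodoprop-1-en-2-yl]-1-methylcyclohexan-1-ol, via alkenylalane 16 (not isolated)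
Conditions: Me3Al (3.5 equiv), Cp2ZrCl2 (20 mol %), CH2Cl2, 0 °C; then I2, THF, −30 °C
Reagents that add atoms: trimethylaluminium, C[Al](C)C; iodine, II
Why: Negishi carboalumination adds methyl and aluminium syn across the terminal alkyne with methyl on the internal carbon, the hydroxyl group is masked in the flask as its aluminium alkoxide, and iodinolysis with retention gives the E iodide.

Step 14
Reactants: 8 (1R)-2,2-dimethyl-6-methylidenecyclohex-3-ene-1-carbaldehyde; 17 (1R,2S,4S)-2-bromo-4-[(1E)-1-iodoprop-1-en-2-yl]-1-methylcyclohexan-1-ol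
Product: 19 (1R,2S,4S)-2-bromo-4-{(2E,4R)-4-[(1R)-2,2-dimethyl-6-methylidenecyclohex-3-en-1-yl]-4-hydroxybut-2-en-2-yl}-1-methylcyclohexan-1-ol, via alkenylchromium dichloride 18 (not isolated)
Conditions: CrCl2 (6 equiv), NiCl2 (2 mol %), DMSO–THF, rt, 8 in 1.5-fold excess; then aq. sodium serinate
Reagents that add atoms: none
Why: Zerovalent nickel, formed from NiCl2 by CrCl2, inserts into the C(sp2)–I bond of 17 with retention of the E geometry and hands the alkenyl group to trivalent chromium, and the resulting alkenylchromium 18 adds to the carbonyl group of 8 to give a chromium alkoxide that is hydrolysed on work-up. The closest known reaction type is the Nozaki–Hiyama–Kishi alkenylation of α-branched aldehydes by 2,2-disubstituted alkenyl iodides. No ring is closed. The one new stereocentre, the carbinol carbon, is controlled by the adjacent ring-A stereocentre through a Felkin–Anh arrangement in which the quaternary CMe2 carbon stands anti to the incoming alkenyl group, the C(=CH2) carbon lies next to the carbonyl oxygen and the hydrogen flanks the trajectory, which leads to the (R)-carbinol. The step needs chemoselectivity for the alkenyl iodide over the secondary alkyl bromide and the free tertiary alcohol, which is secured because unactivated alkyl bromides are not reduced by CrCl2 without a cobalt co-catalyst and because alkenylchromium reagents are not protonated by alcohols. It also needs a non-basic nucleophile, since the α-hydrogen of 8 is both allylic and α to the formyl group, and the low basicity of the chromium reagent should keep this centre from epimerising and the exocyclic alkene from moving into conjugation.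

**Compound list**
1 | geranyl acetate, (2E)-3,7-dimethylocta-2,6-dien-1-yl acetate | CC(C)=CCC/C(C)=C/COC(C)=O | starting material
2 | (2E)-5-[(2S)-3,3-dimethyloxiran-2-yl]-3-methylpent-2-en-1-yl acetate | CC1(C)O[C@H]1CC/C(C)=C/COC(C)=O | intermediate
3 | [(1R,3S)-3-hydroxy-2,2-dimethyl-6-methylidenecyclohexyl]methyl acetate | C=C1CC[C@H](O)C(C)(C)[C@@H]1COC(C)=O | intermediate
4 | [(1R)-2,2-dimethyl-6-methylidene-3-oxocyclohexyl]methyl acetate | C=C1CCC(=O)C(C)(C)[C@@H]1COC(C)=O | intermediate
5 | [(1R,3E)-2,2-dimethyl-6-methylidene-3-[2-(4-methylbenzenesulfonyl)hydrazinylidene]cyclohexyl]methyl acetate | C=C1CC/C(=N\NS(=O)(=O)c2ccc(C)cc2)C(C)(C)[C@@H]1COC(C)=O | intermediate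
6 | lithium [(1R)-3-lithio-2,2-dimethyl-6-methylidenecyclohex-3-en-1-yl]methanolate (not isolated) | C=C1CC=C([Li])C(C)(C)[C@@H]1CO[Li] | intermediate
7 | [(1R)-2,2-dimethyl-6-methylidenecyclohex-3-en-1-yl]methanol | C=C1CC=CC(C)(C)[C@@H]1CO | intermediate
8 | (1R)-2,2-dimethyl-6-methylidenecyclohex-3-ene-1-carbaldehyde | C=C1CC=CC(C)(C)[C@@H]1C=O | intermediate
9 | ethyl (1S,3S,6R)-7-oxabicyclo[4.1.0]heptane-3-carboxylate | CCOC(=O)[C@H]1CC[C@H]2O[C@H]2C1 | starting material
10 | ethyl (1S,3R,4R)-4-hydroxy-3-[(4-methylbenzenesulfonyl)oxy]cyclohexane-1-carboxylate | CCOC(=O)[C@H]1CC[C@@H](O)[C@H](OS(=O)(=O)c2ccc(C)cc2)C1 | intermediate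
11 | ethyl (1S,3R)-3-[(4-methylbenzenesulfonyl)oxy]-4-oxocyclohexane-1-carboxylate | CCOC(=O)[C@H]1CCC(=O)[C@H](OS(=O)(=O)c2ccc(C)cc2)C1 | intermediate
12 | ethyl (1S,3S)-3-bromo-4-oxocyclohexane-1-carboxylate | CCOC(=O)[C@H]1CCC(=O)[C@@H](Br)C1 | intermediate
13 | ethyl (1S,3S,4R)-3-bromo-4-hydroxy-4-methylcyclohexane-1-carboxylate | CCOC(=O)[C@H]1CC[C@@](C)(O)[C@@H](Br)C1 | intermediate
14 | (1S,3S,4R)-3-bromo-4-hydroxy-4-methylcyclohexane-1-carbaldehyde | O=C[C@H]1CC[C@@](C)(O)[C@@H](Br)C1 | intermediate
15 | (1R,2S,4S)-2-bromo-4-ethynyl-1-methylcyclohexan-1-ol | C#C[C@H]1CC[C@@](C)(O)[C@@H](Br)C1 | intermediate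
16 | (E)-alkenyldimethylalane of 15 as its dimethylaluminium alkoxide (not isolated) | C[Al](C)/C=C(\C)[C@H]1CC[C@@](C)(O[Al](C)C)[C@@H](Br)C1 | intermediate
17 | (1R,2S,4S)-2-bromo-4-[(1E)-1-iodoprop-1-en-2-yl]-1-methylcyclohexan-1-ol | I/C=C(\C)[C@H]1CC[C@@](C)(O)[C@@H](Br)C1 | intermediate
18 | (E)-alkenylchromium dichloride derived from 17 (not isolated) | Cl[Cr](Cl)/C=C(\C)[C@H]1CC[C@@](C)(O)[C@@H](Br)C1 | intermediate
19 | (1R,2S,4S)-2-bromo-4-{(2E,4R)-4-[(1R)-2,2-dimethyl-6-methylidenecyclohex-3-en-1-yl]-4-hydroxybut-2-en-2-yl}-1-methylcyclohexan-1-ol | C=C1CC=CC(C)(C)[C@@H]1[C@H](O)/C=C(\C)[C@H]1CC[C@@](C)(O)[C@@H](Br)C1 | target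

Total step count: 14. Longest linear sequence: 8 steps (steps 7–14).

**Steps most likely to fail**

Step 14.
- What may go wrong: single-electron reduction of the secondary C–Br bond by divalent chromium or low-valent nickel, followed by loss of the neighbouring oxygen function. Addition to the hindered aldehyde may also be slow enough for the exocyclic alkene to move into conjugation. Facial discrimination at the carbonyl group may be insufficient.
- Fallback: it replaces the chromium/nickel manifold by halogen–lithium exchange on a masked bromohydrin. It sets out from 17 (with 8) and comes back at 19.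
- Iodide 17 is silylated (Et3SiOTf, 2,6-lutidine, CH2Cl2, −78 °C) to the triethylsilyl ether F1.
- Iodine–lithium exchange (t-BuLi, 2 equiv, Et2O, −78 °C) is much faster at the alkenyl iodide than at the secondary bromide and gives the alkenyllithium F2.
- Aldehyde 8 is added at −78 °C, which under the same Felkin–Anh control should give the coupled silyl ether F3.
- HF·pyridine in THF at 0 °C then frees the tertiary alcohol and returns 19.

Step 9.
- What may go wrong: exchange of the product bromide with free bromide, or enolisation. Either process scrambles the bromine-bearing centre toward the axial epimer.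
- Fallback: it sets this centre by a carbon–hydrogen bond formation instead of a displacement. It sets out from 9 and comes back at 12.
- Epoxide 9 is opened trans-diaxially (LiBr, AcOH, THF) to the bromohydrin F4.
- Dess–Martin oxidation gives the axial bromoketone F5.
- Soft enolisation toward the more acidic CHBr position (Me3SiOTf, Et3N, CH2Cl2, 0 °C) gives the bromo silyl enol ether F6.
- Desilylation in the presence of a proton source (Bu4NF, AcOH, THF, −78 °C) should protonate the enolate carbon from the axial direction. This leaves bromine equatorial, that is 12.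

Step 5.
- What may go wrong: incomplete dianion formation at the hindered hydrazone, and base-induced migration of the skipped diene into conjugation during the warm-up.
- Fallback: it removes the ketone oxygen by a palladium-catalysed reduction under nearly neutral conditions. It sets out from 4 and comes back at 7.
- Ketone 4 is converted (Tf2O, 2,6-di-tert-butyl-4-methylpyridine, CH2Cl2, 0 °C), with the acetate left in place, into the enol triflate F7.
- Formate reduction (Pd(OAc)2, PPh3, HCO2H, Bu3N, DMF, 60 °C) gives the diene acetate F8.
- Methanolysis (K2CO3 cat., MeOH, 0 °C) returns 7.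

**Further compounds**
F1 | step 14 | {[(1R,2S,4S)-2-bromo-4-[(1E)-1-iodoprop-1-en-2-yl]-1-methylcyclohexyl]oxy}triethylsilane | I/C=C(\C)[C@H]1CC[C@@](C)(O[Si](CC)(CC)CC)[C@@H](Br)C1
F2 | step 14 | (E)-alkenyllithium derived from F1 | [Li]/C=C(\C)[C@H]1CC[C@@](C)(O[Si](CC)(CC)CC)[C@@H](Br)C1
F3 | step 14 | triethylsilyl ether of 19 at the tertiary hydroxyl group | C=C1CC=CC(C)(C)[C@@H]1[C@H](O)/C=C(\C)[C@H]1CC[C@@](C)(O[Si](CC)(CC)CC)[C@@H](Br)C1
F4 | step 9 | ethyl (1S,3R,4R)-3-bromo-4-hydroxycyclohexane-1-carboxylate | CCOC(=O)[C@H]1CC[C@@H](O)[C@H](Br)C1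
F5 | step 9 | ethyl (1S,3R)-3-bromo-4-oxocyclohexane-1-carboxylate | CCOC(=O)[C@H]1CCC(=O)[C@H](Br)C1
F6 | step 9 | ethyl (1S)-3-bromo-4-[(trimethylsilyl)oxy]cyclohex-3-ene-1-carboxylate | CCOC(=O)[C@H]1CCC(O[Si](C)(C)C)=C(Br)C1
F7 | step 5 | [(1R)-2,2-dimethyl-6-methylidene-3-[(trifluoromethanesulfonyl)oxy]cyclohex-3-en-1-yl]methyl acetate | C=C1CC=C(OS(=O)(=O)C(F)(F)F)C(C)(C)[C@@H]1COC(C)=O
F8 | step 5 | [(1R)-2,2-dimethyl-6-methylidenecyclohex-3-en-1-yl]methyl acetate | C=C1CC=CC(C)(C)[C@@H]1COC(C)=O
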